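Assumptions: ent-kaurane numbering (C1–C20) is used for every intermediate. Catalysts, bases, solvents and water are not numbered. In step 3 the ligand antipode is the one that delivers Me to the Si face of the enone β-carbon (both antipodes are available).

## Retrosynthetic overview
1. D ring last: the C13–C16 bond comes from an iodine-atom-transfer 5-exo closure of a C16 α-acyl radical onto a 12-chlorocyclohexene. The chlorine is a traceless regiocontrol element, stripped in the same pot.
2. C ring (key step): an intermolecular Diels–Alder reaction of chloroprene with the spiro 3-propanoyl-5,6-dihydropyran-2-one 17. It forms C8–C14 and C9–C11 and sets quaternary C8 and C9 from C10 in one step. This replaces the usual ester-tethered IMDA or the C6–C7 cleavage of an intact kaurane.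
3. B ring: Ti(III) epoxide opening, Giese addition and lactonisation form C9–C10 and the spiro quaternary C10. Acylation and selenoxide elimination then arm the dienophile.
4. A ring and THF acetal: Cu-catalysed asymmetric conjugate methylation sets C4 and is the only external chirality source. Orthoformate trapping of the enolate installs C6, and transacetalisation closes the acetal.
5. Ring order: A → THF acetal → B (δ-lactone) → C → D.

## Route

**Step 1**
Reactants: 1, 3-methoxybenzyl alcohol
Product: 2, 3-(hydroxymethyl)cyclohex-2-en-1-one
Conditions: Li, NH3(l), t-BuOH, THF, −78 → −33 °C; then 2 M HCl, THF, rt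
Reagents that add atoms: water (O)
Why: Birch reduction of the lithium alkoxide (which suppresses benzylic C–O cleavage) gives the 1-methoxy-1,4-diene, and acidic enol-ether hydrolysis with conjugation gives the enone; no stereocentre is formed.

**Step 2**
Reactants: 2; 3, tert-butyldimethylsilyl chloride
Product: 4, 3-{[(tert-butyldimethylsilyl)oxy]methyl}cyclohex-2-en-1-one
Conditions: TBSCl, imidazole, CH2Cl2, 0 °C → rt
Reagents that add atoms: TBSCl, CC(C)(C)[Si](C)(C)Cl
Why: Standard O-silylation masks the C19 hydroxyl against Me3Al and makes it a poor leaving group in the cuprate step.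

**Step 3**
Reactants: 4; 5, trimethylaluminium; 6, trimethylsilyl triflate
Product: 7, (R)-TMS enol ether, 1-methyl-1-(TBSO-methyl)-3-(trimethylsilyloxy)cyclohex-2-ene (4R; C5=C10 enol ether)
Conditions: Me3Al, CuTC (2 mol %), biphenol-derived bis[1-(2-naphthyl)ethyl]amine phosphoramidite (4 mol %), Et2O, −30 °C; then TMSOTf, Et3N, −30 → 0 °C
Reagents that add atoms: Me3Al, C[Al](C)C; TMSOTf, C[Si](C)(C)OS(=O)(=O)C(F)(F)F
Why: Cu-catalysed asymmetric conjugate addition delivers Me to the Si face of the β-carbon and creates the C4 quaternary centre (4R), while O-silylation of the aluminium enolate fixes the C5=C10 regiochemistry that deprotonation could not give.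

**Step 4**
Reactants: 7; 8, trimethyl orthoformate
Product: 9, (3R)-3-(TBSO-methyl)-2-(dimethoxymethyl)-3-methylcyclohexan-1-one (C5 epimer mixture)
Conditions: HC(OMe)3, BF3·OEt2, CH2Cl2, −78 °C
Reagents that add atoms: trimethyl orthoformate, COC(OC)OC
Why: Mukaiyama-type alkylation of the silyl enol ether by the small dimethoxycarbenium ion installs C6 at the acetal oxidation level regiospecifically at hindered C5, whose configuration is irrelevant because it is epimerisable.

**Step 5**
Reactants: 9
Product: 10, (3S,3aS,7aR)-3-methoxy-7a-methylhexahydro-2-benzofuran-4(1H)-one (cis-fused; kaurane 4R,5S,6S; C10 ketone)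
Conditions: CSA (10 mol %), MeOH, 0 °C → rt
Reagents that add atoms: none (the acetal OMe may exchange degenerately with solvent MeOH, CO)
Why: Acidic desilylation and transacetalisation run under thermodynamic control, so C5 epimerises through the enol to the only unstrained cis-fused bicycle (H5 cis to 18-Me) and OMe settles on the convex face trans to C10 (6S).

**Step 6**
Reactants: 10; 11, chloroiodomethane
Product: 12, spiro-epoxide at C10 (O on the concave face and CH2 = C20 on the convex face for the major isomer)
Conditions: ClCH2I, MeLi·LiBr, THF/Et2O, −78 °C → rt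
Reagents that add atoms: chloroiodomethane, ClCI
Why: Chloromethyllithium (Matteson-type carbenoid) adds 1,2 at −78 °C faster than it enolises, which avoids E1cB loss of the β-acetal, and the chlorohydrin alkoxide closes to the epoxide on warming; the C10 configuration is erased in step 7.

**Step 7**
Reactants: 12; 13, 2,2,2-trifluoroethyl acrylate
Product: 14, (4R,5R,6S,10R)-spiro-δ-lactone (C10–C20H2–O–C7(=O)–C8H2–C9H2)
Conditions: Cp2TiCl2 (30 mol %), Zn, 2,4,6-collidine·HCl, THF, rt
Reagents that add atoms: 2,2,2-trifluoroethyl acrylate, C=CC(=O)OCC(F)(F)F
Why: Ti(III) reductive epoxide opening (Nugent–RajanBabu/Gansäuer) gives the tertiary C10 radical, which undergoes Giese addition on the convex face anti to axial C19 and C6 (sets 10R), and the Ti alkoxide then expels trifluoroethoxide to close the lactone.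

**Step 8**
Reactants: 14; 15, N-methoxy-N-methylpropanamide
Product: 16, 8-propanoyl spirolactone (β-keto lactone, C8 epimers/enol)
Conditions: LDA (2.2 equiv), THF, −78 °C; then 15, −78 → 0 °C
Reagents that add atoms: N-methoxy-N-methylpropanamide, CCC(=O)N(C)OC
Why: This is a crossed Claisen C-acylation of the lactone enolate, where the chelated tetrahedral Weinreb adduct prevents O-acylation and over-addition and C8 is the only acidic site.

**Step 9**
Reactants: 16
Product: 17, (4R,5R,6S,10R)-3-propanoyl-5,6-dihydro-2H-pyran-2-one spiro-fused at C10 (C8=C9)
Conditions: PhSeCl, pyridine, CH2Cl2, 0 °C; then 30 % H2O2, 0 °C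
Reagents that add atoms: none
Why: α-Selenenylation of the β-dicarbonyl followed by selenoxide syn-elimination can only use the C9 hydrogens, and quaternary C10 prevents tautomerisation of the alkylidene product.

**Step 10 (key step)**
Reactants: 17; 18, chloroprene (2-chlorobuta-1,3-diene)
Product: 19, (4R,5R,6S,8S,9S,10R)-12-chloro-cyclohex-12-ene adduct (C ring cis-fused to the lactone; propanoyl on C8)
Conditions: 18 (10 equiv), ZnCl2 (1.2 equiv), BHT, CH2Cl2, 0 °C → rt; PPTS, MeOH wash-through if C6 has partly epimerised
Reagents that add atoms: chloroprene, C=CC(Cl)=C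
Why: This is a normal-demand Diels–Alder reaction of a ZnCl2-chelated, doubly activated 2-acyl enoate, in which suprafacial addition makes C7/C10 cis on ring C (8S,9S), the diene takes the lactone face flanked by C1H2 because C6–H blocks the other face, and "para" orientation places Cl on C12 (endo/exo is stereochemically irrelevant).

**Step 11**
Reactants: 19; 20, N-iodosuccinimide
Product: 21, 16-iodo ketone (C16 epimers)
Conditions: LiHMDS, TMSCl, THF, −78 °C; then NIS, −78 → 0 °C, dark
Reagents that add atoms: NIS, O=C1CCC(=O)N1I
Why: C16 is the only enolisable carbon because C8 is quaternary, and halogenation of its silyl enol ether leaves the electron-poor vinyl chloride, the lactone and the acetal untouched.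

**Step 12**
Reactants: 21
Product: 22, ludongnin H
Conditions: (Bu3Sn)2 (15 mol %), hν, PhH, 80 °C; then (TMS)3SiH (4 equiv), AIBN, 85 °C; then DBU (cat.), rt
Reagents that add atoms: none
Why: Proposed new method: iodine-atom-transfer conditions keep regenerating the C16 α-acyl radical until it closes 5-exo from the axial C8 acyl group onto the unsubstituted C13 (C12 is blocked by Cl and the product radical is α-chloro-stabilised, disfavouring the [2.2.2] mode), the bridge geometry fixes 13R, silane then replaces both C12–I and C12–Cl by H, and DBU equilibrates C16 to the exo methyl (16S); the closest known chemistry is atom-transfer cyclisation of α-iodo ketones followed by radical hydrodehalogenation.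

## Compound list
| No. | Name | SMILES | Role |
|---|---|---|---|
| 1 | 3-methoxybenzyl alcohol | COc1cccc(CO)c1 | starting material |
| 2 | 3-(hydroxymethyl)cyclohex-2-en-1-one | O=C1C=C(CO)CCC1 | intermediate |
| 3 | TBSCl | CC(C)(C)[Si](C)(C)Cl | starting material |
| 4 | 3-(TBSO-methyl)cyclohex-2-en-1-one | O=C1C=C(CO[Si](C)(C)C(C)(C)C)CCC1 | intermediate |
| 5 | trimethylaluminium | C[Al](C)C | starting material |
| 6 | TMSOTf | C[Si](C)(C)OS(=O)(=O)C(F)(F)F | starting material |
| 7 | (R)-TMS enol ether | C[Si](C)(C)OC1=C[C@](C)(CO[Si](C)(C)C(C)(C)C)CCC1 | intermediate |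
| 8 | trimethyl orthoformate | COC(OC)OC | starting material |
| 9 | (3R)-2-(dimethoxymethyl) ketone (C5 epimers) | COC(OC)C1C(=O)CCC[C@@]1(C)CO[Si](C)(C)C(C)(C)C | intermediate |
| 10 | cis-fused methoxy-acetal ketone | CO[C@H]1OC[C@]2(C)CCCC(=O)[C@H]12 | intermediate |
| 11 | chloroiodomethane | ClCI | starting material |
| 12 | C10 spiro-epoxide (major epimer drawn; both converge) | CO[C@H]1OC[C@]2(C)CCC[C@@]3(CO3)[C@H]12 | intermediate |
| 13 | 2,2,2-trifluoroethyl acrylate | C=CC(=O)OCC(F)(F)F | starting material |
| 14 | spiro-δ-lactone | CO[C@H]1OC[C@]2(C)CCC[C@]3(COC(=O)CC3)[C@H]12 | intermediate |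
| 15 | N-methoxy-N-methylpropanamide | CCC(=O)N(C)OC | starting material |
| 16 | 8-propanoyl lactone (C8 epimers/enol) | CO[C@H]1OC[C@]2(C)CCC[C@]3(COC(=O)C(C(=O)CC)C3)[C@H]12 | intermediate |
| 17 | spiro 3-propanoyl-dihydropyranone | CO[C@H]1OC[C@]2(C)CCC[C@]3(COC(=O)C(C(=O)CC)=C3)[C@H]12 | intermediate |
| 18 | chloroprene | C=CC(Cl)=C | starting material |
| 19 | Diels–Alder adduct | CO[C@H]1OC[C@]2(C)CCC[C@]3(COC(=O)[C@@]4(C(=O)CC)CC=C(Cl)C[C@H]43)[C@H]12 | intermediate |
| 20 | N-iodosuccinimide | O=C1CCC(=O)N1I | starting material |
| 21 | 16-iodo ketone (C16 epimers) | CO[C@H]1OC[C@]2(C)CCC[C@]3(COC(=O)[C@@]4(C(=O)C(C)I)CC=C(Cl)C[C@H]43)[C@H]12 | intermediate |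
| 22 | ludongnin H | CO[C@H]1OC[C@]2(C)CCC[C@]3(COC(=O)[C@@]45C[C@@H](CC[C@H]43)[C@H](C)C5=O)[C@H]12 | target |

## Summary
Total steps: 12. Longest linear sequence: 12 (from 1).

Where each stereocentre is set:
- C4: step 3.
- C5 and C6: step 5 (self-correcting under MeOH/H+).
- C10: step 7.
- C8 and C9: step 10.
- C13 and C16: step 12.

Steps most likely to fail:

1. **Step 10 (Diels–Alder).**
   - Risks: the dienophile is neopentyl and trisubstituted. Chloroprene is sluggish and polymerisable. Hetero-Diels–Alder reaction or acetal ionisation could compete.
   - Fallback: change the activating group and the order of events.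
     - Formylate 14 (HCO2Et) instead of running step 8.
     - Dehydrogenate to the smaller, more reactive 3-formyl dihydropyranone, which should cycloadd thermally without a Lewis acid.
     - Build the C15–C16–C17 ketone after the cycloaddition by EtMgBr addition and oxidation.

2. **Step 12 (radical closure).**
   - Risks: the closure puts the carbonyl inside the forming five-membered ring (enol-endo-type geometry). It must also go through the ring-C conformer with C10 axial. Simple reduction or [2.2.2] products are therefore possible.
   - Fallback: invert the polarity of the bond formation, at a cost of two extra steps.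
     - Run step 10 with 2-(TBSO)buta-1,3-diene so that C13 becomes a regiodefined enol-ether carbon.
     - Halogenate C16 through its lithium enolate.
     - Release the C12 enolate with fluoride, which closes by a favoured 5-(enolexo)-exo-tet alkylation.
     - Delete the C12 ketone through its tosylhydrazone with catecholborane.

3. **Step 3 (ACA on a γ-silyloxy enone with Al-enolate silylation).**
   - Risks: low ee, reductive loss of the OTBS group, or poor trapping of the aluminium enolate.
   - Fallback: form C4–C19 instead of C4–C18.
     - Run a Cu/NHC-catalysed asymmetric addition of a vinylalane to commercial 3-methylcyclohex-2-enone with the same TMS trapping.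
     - Carry the vinyl group through step 4.
     - Unveil C19–OH by ozonolysis and selective aldehyde reduction, which triggers the same acetal closure to 10.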